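## Structural features

Compound 30 is a pentacyclic amino dilactone built around a cyclopentane, ring A, whose atoms are labelled C-a (ethyl-bearing), C-b (lactone oxygen), C-d, C-q (fully substituted amino carbon) and C-e (ring-fusion methine). C-q belongs to three rings: ring A, the pyrrolidine ring B (N, C-q, two CH2, C-p) and the azepane ring C (N, four CH2, C-e, C-q). A γ-lactone, ring D, is cis-fused to ring A across C-b–C-d and contains the tertiary carbinol C-c(OH)(CH3); an α-methyl-γ-butyrolactone, ring E, hangs from C-p. All five ring-A carbons are stereocentres and C-c makes six in a row. Nitrogen and the ethyl group lie on one face of ring A (the N-face); the pyrrolidine CH2, ring D and the azepane carbon on C-e lie on the other (the carbon face). Ring C is therefore trans-fused to ring A and N is trans to C-c; C-p and ring E show the threo, cis-methyl pattern (C-a R, C-b S, C-c S, C-d R, C-q S, C-e R, C-p S, ring E S,S). The fragile groups are the two lactones (hydride, hydroxide, strong base), the epimerisable α-centre of ring E, the amine (oxidants) and the tertiary α-hydroxy lactone (strong acid). The real difficulty is C-q, an α-tertiary amine carbon flanked by two methine stereocentres and locked into a trans 5/7 fusion, together with hydroxylating ring D without touching ring E. The key step uses the array N–C-q–C-d(–C-c), with N and C-c trans and oxygen on C-b two ring atoms from C-q. With a carbonyl at C-b and a double bond C-a=C-e, ring A is a trans-4-amino-5-alkylcyclopent-2-enone, and the spiro attachment of ring B at C-q corresponds to a furan carrying the amine on a three-carbon tether at its 5-position.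

## Logic of the disconnections

30 ⇒ 29. The two C–H bonds at the α- and β-carbons of ring E are removed. An unsaturated ring E is what a silyloxyfuran addition delivers, and the epimerisable α-methyl centre then appears only in the last step. One stereocentre is removed; the hydrogenation must take place on the face of ring E turned away from C-p.

29 ⇒ 28 + 26. The bond between C-p and the γ-carbon of ring E is cut. It is the only C–C bond joining the side-chain lactone to the core, and cutting it removes ring E and two stereocentres. The vinylogous Mannich addition must attack C-p of 28 on the face of ring B remote from ring C and give the threo pair, with a free tertiary alcohol and ring D present.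

28 ⇒ 24 (through 27). The N–CH2 bond of ring C is cut. A ring closure that formed the C-e–CH2 bond from a chain on nitrogen would deliver that carbon to the N-face of the planar enone, which is the wrong face for a trans fusion. Closing at nitrogen leaves the configuration of C-e to an earlier intermolecular step. Alkylating the C=N nitrogen of 24 also creates the iminium ion at C-p only, which oxidation of a finished tertiary amine could not guarantee. The demand is a seven-membered closure by an sp2 nitrogen that outruns intermolecular alkylation.

24 ⇒ 22. The C=N bond is returned to N–H and C–H. C-q has no hydrogen, so oxidation can only go towards C-p; the oxidant must leave both hydroxyl groups alone.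

22 ⇒ 21. N–H and O–H are traced back to an N–aryl and an O–benzyl bond, both with 4-methoxyphenyl groups, so that one oxidant removes them together. The aryl group is what step 6 requires and it keeps nitrogen non-basic through the enolate and oxidation steps. The cleavage must spare the tertiary alcohol and ring D.

21 ⇒ 19. The C-c–OH bond is cut. Oxygenation of the ring-D enolate on its convex face places hydroxyl exo and methyl endo as in 30, so the configuration of C-c in 19 does not matter. Ring D must be the only enolisable carbonyl present, which is why this precedes ring E.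

19 ⇒ 17. The acyl C–O bond of ring D is opened and the carbonyl carbon lowered to CH2OH. A protected primary alcohol passes through step 6, whereas an ester β to the carbinol carbon of 9 would divert the cation to an acrylate. The oxidation must select the primary alcohol and tolerate an electron-rich aryl amine.

17 ⇒ 16. An O–Si bond is restored. The silyl ether masks the arm from step 1 to this point and must come off without touching the benzyl-type ether.

16 ⇒ 15. The C-b–H bond is cut (alcohol to ketone). The ketone is the carbonyl of the rearrangement product; hydride must arrive from the N-face so that the hydroxyl is cis to the arm.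

15 ⇒ 13. The C-a–ethyl bond is cut. The enol ether fixes the enolate on the C-a side, away from C-d, where an enolate could expel the β-amino group. The alkylation must be faster than proton exchange.

13 ⇒ 10 + 11 (through 12). The C-e–CH2 bond is cut. The four-carbon chain is added to the enone of 10 by an external nucleophile, which can approach anti to the C–N bond at C-q. This is the step that decides the trans 5/7 fusion. The chain end must be inert to enolates, hence an ether and not a halide.

10 ⇒ 9. The N–C-q and C-q–C-d bonds are cut and rings A and B opened in one operation, which turns a spiro bicycle with two adjacent stereocentres into a flat 2,5-disubstituted furan. The rearrangement must give the trans pair in one absolute sense and must outrun loss of the β-hydrogen from the furfuryl cation. The silyl group has to survive acid and the water set free, so tert-butyldiphenylsilyl replaces a more labile trialkylsilyl group.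

9 ⇒ 7 + 3 (through 8). The bond between furan C5 and the carbinol carbon is cut. Both carbinol epimers serve, since that carbon is ionised in the next step. The N–H is left unprotected and simply deprotonated.

7 ⇒ 6 ⇒ 4 + 5. The N–CH2 bond is traced to an amide and the amide C–N bond is cut; both operations are routine.

3 ⇒ 2 ⇒ 1. The aldehyde is traced to the ester and the O–Si bond is cut. The stereocentre of 1 serves only to make the two possible products of step 6 diastereomers and is erased in step 12.

26 ⇒ 25. The O–Si bond is cut; 26 is the silyl dienol ether of 25.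

## Other disconnections considered

Alternative 1: The N–C-q bond is cut together with the N–acyl bond of a lactam precursor, leading from lactam A2 back to the angular azido ketone A1. A1 is a trans-fused hydrindanone already carrying rings D and E and a secondary azide on a three-carbon arm at C-q. In the forward sense acid would add the azide to the ketone, C-q would migrate from carbon to nitrogen with loss of N2, and rings B and C would close together (intramolecular Schmidt reaction).
- In its favour: C-q would be transferred with retention from an all-carbon quaternary centre, for which enolate or cycloaddition chemistry is available. A2 is a single carbonyl reduction away from 30, so the key step lies later and is more convergent than in the chosen plan; on this point the alternative is the better one.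
- Against it here: A1 holds all nine stereocentres and both lactones, so the problem is moved and not solved. Migration of the CH2 carbon instead of C-q would give a bridged isomer. The acid needed meets the tertiary α-hydroxy lactone. The final reduction must distinguish a lactam from two lactones.
- Comparison: on structure the two plans are equal in fixing the C-q–N bond with defined configuration. On mechanism both are cationic rearrangements with one acid-sensitive stage. On step economy the chosen plan builds rings A and B early from flat precursors, whereas A1 needs ring A, the hydrindanone and every substituent beforehand, so the alternative should be the longer route.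

Alternative 2: The C-e–CH2 bond of ring A and the N–C-q bond are cut, leading from the tricyclic hydroxy lactam A4 back to A3. A3 is an N-benzyl ten-membered lactam with a trisubstituted ring alkene and a glycidyl side chain. In the forward sense a Lewis acid would open the epoxide at its CH2 by attack of the ring alkene, the tertiary cation at C-q would be captured across the ring by the lactam nitrogen, and benzyl would be lost.
- In its favour: three rings and the C-q/C-e pair would arise from a monocycle in one operation, a larger gain per step than in the chosen key step. Anti addition across a ring alkene of matching geometry would give the trans relation of N and the azepane carbon directly, which the chosen plan must earn in a separate conjugate addition. On both points the alternative is the better one. The lactam carbonyl sits at C-p and could later serve to introduce ring E, which is at least equal to the imine route used here.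
- Against it here: A4 has bare methylene groups at C-a and C-d, so the ethyl group and the lactone arm would have to be placed on either side of a C-b ketone, one next to the quaternary carbon, with the arm/N relation not preordained. Alkene attack at the primary epoxide carbon is the electronically less favoured opening. The amide oxygen should compete with nitrogen for the cation. The medium ring with defined alkene geometry is costly.
- Comparison: better on ring count and on the trans fusion, worse on the arm stereocentre (which the electrocyclisation delivers together with C-q) and on mechanistic risk; step economy is probably no better.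

Alternative 3: The C-q–C-e bond and the neighbouring CH2–CH2 bond of ring C are cut, leading from the keto imine A6 back to the N-Boc 5-alkenyl pyrrolin-3-one A5. In the forward sense irradiation would join the vinylogous amide and the terminal alkene to a cyclobutane, and removal of the carbamate would trigger retro-Mannich opening to the cyclopenta-fused azepinone imine.
- In its favour: rings A and C and the centre C-e would form in one operation under neutral conditions, which is equal or better for protecting-group tolerance than an acid-mediated step. The C-b oxygen is present from the start and relays its configuration to C-e. C-e is fixed in the key step, whereas the chosen plan fixes it afterwards.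
- Against it here: C-q is left as an sp2 imine carbon, so the hardest centre must still be made by addition to an enolisable ketimine with facial control. Ring B is absent. The azepanone carbonyl is surplus. C-a and C-d are unsubstituted, which brings back the double alkylation problem of alternative 2.
- Comparison: equal in rings formed per step, better in the timing of C-e, worse in that C-q and C-d remain open and more steps follow the key step.

Key step: step 6

Assumption: the phosphoric acid is used as the catalyst enantiomer that matches the desired sense of ring closure, and 11 and 25 are taken as catalogue compounds.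

## Steps

Step 1
Reactants: 1 methyl (2R)-3-hydroxy-2-methylpropanoate
Product: 2 methyl (2R)-3-[tert-butyl(diphenyl)silyl]oxy-2-methylpropanoate
Conditions: t-BuPh2SiCl, imidazole, DMF, 0 °C to rt
Reagents that add atoms: tert-butyl(chloro)diphenylsilane, CC(C)(C)[Si](Cl)(c1ccccc1)c1ccccc1
Why: Silylation of a primary alcohol; the bulky diphenylsilyl ether is chosen because it must survive the acid and the water released in step 6, where a tert-butyldimethylsilyl ether would be at risk.

Step 2
Reactants: 2 methyl (2R)-3-[tert-butyl(diphenyl)silyl]oxy-2-methylpropanoate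
Product: 3 (2R)-3-[tert-butyl(diphenyl)silyl]oxy-2-methylpropanal
Conditions: i-Bu2AlH (1.1 equiv), CH2Cl2, −78 °C; aq potassium sodium tartrate
Reagents that add atoms: none
Why: Partial ester reduction through the aluminium hemiacetal, which is stable at −78 °C; the α-stereocentre should be kept if the aldehyde is used at once without chromatography.

Step 3
Reactants: 4 3-(furan-2-yl)propanoic acid; 5 4-methoxyaniline
Product: 6 3-(furan-2-yl)-N-(4-methoxyphenyl)propanamide
Conditions: EDC·HCl, DMAP (cat.), CH2Cl2, rt
Reagents that add atoms: none
Why: Carbodiimide amide coupling of an unhindered acid and an aniline.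

Step 4
Reactants: 6 3-(furan-2-yl)-N-(4-methoxyphenyl)propanamide
Product: 7 N-[3-(furan-2-yl)propyl]-4-methoxyaniline
Conditions: LiAlH4, THF, reflux; aq NaOH
Reagents that add atoms: none
Why: Hydride reduction of a secondary amide to the amine; the furan is inert to LiAlH4.

Step 5
Reactants: 7 N-[3-(furan-2-yl)propyl]-4-methoxyaniline; 3 (2R)-3-[tert-butyl(diphenyl)silyl]oxy-2-methylpropanal
Product: 9 (2R)-3-[tert-butyl(diphenyl)silyl]oxy-1-{5-[3-(4-methoxyanilino)propyl]furan-2-yl}-2-methylpropan-1-ol (both C-1 epimers), via dilithio species 8 (not isolated)
Conditions: n-BuLi (2.2 equiv), THF, −78 to 0 °C; then 3, −78 °C; then H2O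
Reagents that add atoms: none
Why: Directed metalation then 1,2-addition: the first equivalent of base removes N–H and the second lithiates the only free α-position of the furan, whose carbanion adds to the aldehyde much faster than the hindered lithium anilide; the new carbinol configuration is immaterial because that carbon is ionised in step 6.

Step 6
Reactants: 9 (2R)-3-[tert-butyl(diphenyl)silyl]oxy-1-{5-[3-(4-methoxyanilino)propyl]furan-2-yl}-2-methylpropan-1-ol
Product: 10 (5S,6R)-6-{(2S)-1-[tert-butyl(diphenyl)silyl]oxypropan-2-yl}-1-(4-methoxyphenyl)-1-azaspiro[4.4]non-8-en-7-one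
Conditions: 3,3′-bis(2,4,6-triisopropylphenyl)-1,1′-binaphthalene-2,2′-diyl hydrogen phosphate (10 mol %, the enantiomer that delivers 10), CHCl3, 40 °C
Reagents that add atoms: none
Why: The acid protonates the carbinol and water leaves, giving a furfuryl cation paired with the chiral phosphate; the aniline nitrogen adds to furan C5 in a 5-exo-trig closure that forms ring B as a spiro N,O-aminal. The aminal opens at its C–O bond to a 1-amino-4-hydroxypentadienyl cation, which closes ring A by thermal conrotatory 4π electrocyclisation between the former carbinol carbon and former furan C5, and the dienol tautomerises to the enone. This is the intramolecular aza-Piancatelli rearrangement, known for tethered anilines under Lewis or Brønsted acids and in enantioselective form under chiral phosphoric acids. Conrotation of the out,out cation fixes the relative configuration of C-q and C-d with N trans to the arm; the absolute sense should come from the phosphate, hydrogen-bonded to the dienol hydroxyl during closure. Because the arm already holds a stereocentre, the product of opposite sense is a diastereomer and should be removable by chromatography. The step needs N-attack and cyclisation to beat loss of the β-hydrogen: the aniline is the only nucleophile five atoms from C5, it is too weakly basic to quench the acid, and an alkenylfuran formed by E1 loss can re-enter by reprotonation.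

Step 7
Reactants: 10 (5S,6R)-6-{(2S)-1-[tert-butyl(diphenyl)silyl]oxypropan-2-yl}-1-(4-methoxyphenyl)-1-azaspiro[4.4]non-8-en-7-one; 11 1-[(4-bromobutoxy)methyl]-4-methoxybenzene
Product: 13 6-{(2S)-1-[tert-butyl(diphenyl)silyl]oxypropan-2-yl}-9-{4-[(4-methoxybenzyl)oxy]butyl}-1-(4-methoxyphenyl)-7-(trimethylsilyloxy)-1-azaspiro[4.4]non-7-ene (C-9 chain on the carbon face), via Grignard reagent 12 (not isolated)
Conditions: 11, Mg, THF, 40 °C; then CuBr·SMe2 (20 mol %), Me3SiCl, 10, THF, −78 °C; Et3N, pentane
Reagents that add atoms: chlorotrimethylsilane, C[Si](C)(C)Cl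
Why: Copper-catalysed conjugate addition of a Grignard reagent accelerated by the silyl chloride, which traps the enolate as its silyl enol ether. The nucleophile should reach C-e anti to the C–N bond at C-q, on the face that carries only the pyrrolidine CH2 and not the N-aryl group, which places the chain on the carbon face.

Step 8
Reactants: 13 6-{(2S)-1-[tert-butyl(diphenyl)silyl]oxypropan-2-yl}-9-{4-[(4-methoxybenzyl)oxy]butyl}-1-(4-methoxyphenyl)-7-(trimethylsilyloxy)-1-azaspiro[4.4]non-7-ene
Product: 15 6-{(2S)-1-[tert-butyl(diphenyl)silyl]oxypropan-2-yl}-8-ethyl-9-{4-[(4-methoxybenzyl)oxy]butyl}-1-(4-methoxyphenyl)-1-azaspiro[4.4]nonan-7-one (ethyl on the N-face), via lithium enolate 14 (not isolated)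
Conditions: MeLi, THF, 0 °C; then EtI, DMPU, −40 to 0 °C
Reagents that add atoms: iodoethane, CCI
Why: Regiospecific enolate alkylation: MeLi cleaves the O–Si bond to the lithium enolate on the C-a side, which is C-alkylated by iodoethane anti to the neighbouring chain. The trans 2,3-arrangement is also the more stable one, so equilibration would not harm it.

Step 9
Reactants: 15 6-{(2S)-1-[tert-butyl(diphenyl)silyl]oxypropan-2-yl}-8-ethyl-9-{4-[(4-methoxybenzyl)oxy]butyl}-1-(4-methoxyphenyl)-1-azaspiro[4.4]nonan-7-one
Product: 16 6-{(2S)-1-[tert-butyl(diphenyl)silyl]oxypropan-2-yl}-8-ethyl-9-{4-[(4-methoxybenzyl)oxy]butyl}-1-(4-methoxyphenyl)-1-azaspiro[4.4]nonan-7-ol (hydroxyl on the carbon face; cis to the arm)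
Conditions: LiBH(s-Bu)3, THF, −78 °C; then aq NaOH
Reagents that add atoms: none
Why: Ketone reduction by a bulky trialkylborohydride; hydride should approach C-b from the N-face, anti to the branched arm on C-d, which puts the hydroxyl cis to the arm as the lactone requires. Reduction at this point also removes the β-amino ketone, which could open by retro-aza-Michael reaction.

Step 10
Reactants: 16 6-{(2S)-1-[tert-butyl(diphenyl)silyl]oxypropan-2-yl}-8-ethyl-9-{4-[(4-methoxybenzyl)oxy]butyl}-1-(4-methoxyphenyl)-1-azaspiro[4.4]nonan-7-ol
Product: 17 8-ethyl-6-[(2S)-1-hydroxypropan-2-yl]-9-{4-[(4-methoxybenzyl)oxy]butyl}-1-(4-methoxyphenyl)-1-azaspiro[4.4]nonan-7-ol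
Conditions: Bu4NF, THF, rt
Reagents that add atoms: none
Why: Fluoride cleavage of the silyl ether; the benzyl-type ether and the aryl amine are inert to fluoride.

Step 11
Reactants: 17 8-ethyl-6-[(2S)-1-hydroxypropan-2-yl]-9-{4-[(4-methoxybenzyl)oxy]butyl}-1-(4-methoxyphenyl)-1-azaspiro[4.4]nonan-7-ol
Product: 19 6-ethyl-5-{4-[(4-methoxybenzyl)oxy]butyl}-1′-(4-methoxyphenyl)-3-methylhexahydrospiro[cyclopenta[b]furan-4,2′-pyrrolidin]-2-one (ring D cis-fused), via lactol 18 (not isolated)
Conditions: Cu(MeCN)4OTf, 2,2′-bipyridine, TEMPO, N-methylimidazole (10 mol % each), air, MeCN, rt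
Reagents that add atoms: none
Why: Aerobic copper/nitroxyl oxidative lactonisation: the primary alcohol is oxidised in preference to the hindered secondary one, the aldehyde closes onto the cis hydroxyl, and the lactol is oxidised on to the lactone. Divalent copper and the nitroxyl are mild enough that the electron-rich N-aryl amine should survive, which stronger oxidants would not allow.

Step 12
Reactants: 19 6-ethyl-5-{4-[(4-methoxybenzyl)oxy]butyl}-1′-(4-methoxyphenyl)-3-methylhexahydrospiro[cyclopenta[b]furan-4,2′-pyrrolidin]-2-one
Product: 21 6-ethyl-3-hydroxy-5-{4-[(4-methoxybenzyl)oxy]butyl}-1′-(4-methoxyphenyl)-3-methylhexahydrospiro[cyclopenta[b]furan-4,2′-pyrrolidin]-2-one (hydroxyl exo), via potassium enolate 20 (not isolated)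
Conditions: KN(SiMe3)2, THF, −78 to −40 °C; then 3-phenyl-2-(phenylsulfonyl)oxaziridine, −78 °C; then AcOH
Reagents that add atoms: 3-phenyl-2-(phenylsulfonyl)oxaziridine, O=S(=O)(c1ccccc1)N1OC1c1ccccc1
Why: Enolate oxidation with an N-sulfonyloxaziridine; the planar ring-D enolate is attacked on its convex face, away from ring A and the pyrrolidine CH2, so hydroxyl ends exo and methyl endo and the earlier configuration of C-c is erased. Ring D is the only enolisable carbonyl group at this stage.

Step 13
Reactants: 21 6-ethyl-3-hydroxy-5-{4-[(4-methoxybenzyl)oxy]butyl}-1′-(4-methoxyphenyl)-3-methylhexahydrospiro[cyclopenta[b]furan-4,2′-pyrrolidin]-2-one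
Product: 22 6-ethyl-3-hydroxy-5-(4-hydroxybutyl)-3-methylhexahydrospiro[cyclopenta[b]furan-4,2′-pyrrolidin]-2-one
Conditions: (NH4)2Ce(NO3)6 (5 equiv), MeCN/H2O, 0 °C; acid–base extraction
Reagents that add atoms: none
Why: Oxidative deprotection by tetravalent cerium: the N-(4-methoxyphenyl) group is oxidised to a quinone iminium ion and hydrolysed off, and the 4-methoxybenzyl ether is cleaved through its benzylic cation. One reagent thus frees both the secondary amine and the primary alcohol.

Step 14
Reactants: 22 6-ethyl-3-hydroxy-5-(4-hydroxybutyl)-3-methylhexahydrospiro[cyclopenta[b]furan-4,2′-pyrrolidin]-2-one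
Product: 24 the 1-pyrroline of 22 (C=N between N and C-p; otherwise unchanged), via N-chloroamine 23 (not isolated)
Conditions: N-chlorosuccinimide, CH2Cl2, 0 °C; then DBU, rt
Reagents that add atoms: none
Why: Amine-to-imine oxidation by N-chlorination and base-induced dehydrochlorination; only C-p carries hydrogen next to nitrogen, so the C=N bond can form in one position only.

Step 15
Reactants: 25 3-methylfuran-2(5H)-one
Product: 26 triisopropyl[(3-methylfuran-2-yl)oxy]silane
Conditions: i-Pr3SiOTf, Et3N, CH2Cl2, 0 °C
Reagents that add atoms: triisopropylsilyl trifluoromethanesulfonate, CC(C)[Si](OS(=O)(=O)C(F)(F)F)(C(C)C)C(C)C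
Why: Soft enolisation and O-silylation of the butenolide to its 2-silyloxyfuran.

Step 16
Reactants: 24 the 1-pyrroline of 22; 26 triisopropyl[(3-methylfuran-2-yl)oxy]silane
Product: 29 the 2,3-didehydro-ring-E precursor of 30 (butenolide attached to C-p through its γ-carbon; rings A to D as in 30), via iodo imine 27 (not isolated), via iminium iodide 28 (not isolated)
Conditions: PPh3, I2, imidazole, MeCN, 0 to 60 °C; then 26, 0 °C to rt; aq NaHCO3
Reagents that add atoms: none
Why: Appel iodination of the primary alcohol, intramolecular N-alkylation of the cyclic imine (which closes ring C at nitrogen and creates the iminium ion at C-p only) and vinylogous Mannich addition of the silyloxyfuran. The nucleophile should add to C-p on the face of ring B remote from ring C, and the usual threo preference of such additions gives the C-p/ring-E relation of the target.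

Step 17
Reactants: 29 the 2,3-didehydro-ring-E precursor of 30
Product: 30 CNP0260919.2
Conditions: H2 (1 atm), Pd/C, EtOH, rt
Reagents that add atoms: none
Why: Heterogeneous hydrogenation of the butenolide; hydrogen should add to the face opposite the bulky amine substituent on the γ-carbon, which places the α-methyl group cis to it.

## Compound list

1 | methyl (2R)-3-hydroxy-2-methylpropanoate | COC(=O)[C@H](C)CO | starting material
2 | methyl (2R)-3-[tert-butyl(diphenyl)silyl]oxy-2-methylpropanoate | COC(=O)[C@H](C)CO[Si](c1ccccc1)(c1ccccc1)C(C)(C)C | intermediate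
3 | (2R)-3-[tert-butyl(diphenyl)silyl]oxy-2-methylpropanal | O=C[C@H](C)CO[Si](c1ccccc1)(c1ccccc1)C(C)(C)C | intermediate
4 | 3-(furan-2-yl)propanoic acid | OC(=O)CCc1ccco1 | starting material
5 | 4-methoxyaniline | COc1ccc(N)cc1 | starting material
6 | 3-(furan-2-yl)-N-(4-methoxyphenyl)propanamide | COc1ccc(NC(=O)CCc2ccco2)cc1 | intermediate
7 | N-[3-(furan-2-yl)propyl]-4-methoxyaniline | COc1ccc(NCCCc2ccco2)cc1 | intermediate
8 | N,5-dilithio derivative of 7 (lithium anilide, 5-lithiofuran) | [Li]c1ccc(CCCN([Li])c2ccc(OC)cc2)o1 | intermediate
9 | (2R)-3-[tert-butyl(diphenyl)silyl]oxy-1-{5-[3-(4-methoxyanilino)propyl]furan-2-yl}-2-methylpropan-1-ol, both C-1 epimers | OC(c1ccc(CCCNc2ccc(OC)cc2)o1)[C@H](C)CO[Si](c1ccccc1)(c1ccccc1)C(C)(C)C | intermediate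
10 | (5S,6R)-6-{(2S)-1-[tert-butyl(diphenyl)silyl]oxypropan-2-yl}-1-(4-methoxyphenyl)-1-azaspiro[4.4]non-8-en-7-one | O=C1C=C[C@@]2(CCCN2c2ccc(OC)cc2)[C@H]1[C@H](C)CO[Si](c1ccccc1)(c1ccccc1)C(C)(C)C | intermediate
11 | 1-[(4-bromobutoxy)methyl]-4-methoxybenzene | COc1ccc(COCCCCBr)cc1 | starting material
12 | {4-[(4-methoxybenzyl)oxy]butyl}magnesium bromide | COc1ccc(COCCCC[Mg]Br)cc1 | intermediate
13 | 6-{(2S)-1-[tert-butyl(diphenyl)silyl]oxypropan-2-yl}-9-{4-[(4-methoxybenzyl)oxy]butyl}-1-(4-methoxyphenyl)-7-(trimethylsilyloxy)-1-azaspiro[4.4]non-7-ene, C-9 chain on the carbon face (trans to N) | C[Si](C)(C)OC1=C[C@@H](CCCCOCc3ccc(OC)cc3)[C@@]2(CCCN2c2ccc(OC)cc2)[C@H]1[C@H](C)CO[Si](c1ccccc1)(c1ccccc1)C(C)(C)C | intermediate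
14 | lithium enolate corresponding to 13 (O–Li in place of O–SiMe3) | [Li]OC1=C[C@@H](CCCCOCc3ccc(OC)cc3)[C@@]2(CCCN2c2ccc(OC)cc2)[C@H]1[C@H](C)CO[Si](c1ccccc1)(c1ccccc1)C(C)(C)C | intermediate
15 | 6-{(2S)-1-[tert-butyl(diphenyl)silyl]oxypropan-2-yl}-8-ethyl-9-{4-[(4-methoxybenzyl)oxy]butyl}-1-(4-methoxyphenyl)-1-azaspiro[4.4]nonan-7-one, ethyl on the N-face, chain and arm on the carbon face | CC[C@H]1C(=O)[C@H]([C@H](C)CO[Si](c3ccccc3)(c3ccccc3)C(C)(C)C)[C@]2(CCCN2c2ccc(OC)cc2)[C@@H]1CCCCOCc1ccc(OC)cc1 | intermediate
16 | the 7-ol from 15, hydroxyl on the carbon face (cis to the arm, trans to ethyl) | CC[C@H]1[C@H](O)[C@H]([C@H](C)CO[Si](c3ccccc3)(c3ccccc3)C(C)(C)C)[C@]2(CCCN2c2ccc(OC)cc2)[C@@H]1CCCCOCc1ccc(OC)cc1 | intermediate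
17 | 8-ethyl-6-[(2S)-1-hydroxypropan-2-yl]-9-{4-[(4-methoxybenzyl)oxy]butyl}-1-(4-methoxyphenyl)-1-azaspiro[4.4]nonan-7-ol, configuration as in 16 | CC[C@H]1[C@H](O)[C@H]([C@H](C)CO)[C@]2(CCCN2c2ccc(OC)cc2)[C@@H]1CCCCOCc1ccc(OC)cc1 | intermediate
18 | cis-fused lactol of 17 (2-hydroxy analogue of 19, either anomer) | CC[C@H]1[C@@H]2OC(O)[C@@H](C)[C@@H]2[C@]3(CCCN3c3ccc(OC)cc3)[C@@H]1CCCCOCc1ccc(OC)cc1 | intermediate
19 | 6-ethyl-5-{4-[(4-methoxybenzyl)oxy]butyl}-1′-(4-methoxyphenyl)-3-methylhexahydrospiro[cyclopenta[b]furan-4,2′-pyrrolidin]-2-one, ring D cis-fused, 3-methyl exo | CC[C@H]1[C@@H]2OC(=O)[C@@H](C)[C@@H]2[C@]3(CCCN3c3ccc(OC)cc3)[C@@H]1CCCCOCc1ccc(OC)cc1 | intermediate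
20 | potassium enolate of 19 | CC[C@H]1[C@@H]2OC(O[K])=C(C)[C@@H]2[C@]3(CCCN3c3ccc(OC)cc3)[C@@H]1CCCCOCc1ccc(OC)cc1 | intermediate
21 | 3-hydroxy derivative of 19, hydroxyl exo and methyl endo (C-c as in 30) | CC[C@H]1[C@@H]2OC(=O)[C@@](C)(O)[C@@H]2[C@]3(CCCN3c3ccc(OC)cc3)[C@@H]1CCCCOCc1ccc(OC)cc1 | intermediate
22 | 6-ethyl-3-hydroxy-5-(4-hydroxybutyl)-3-methylhexahydrospiro[cyclopenta[b]furan-4,2′-pyrrolidin]-2-one (free N–H) | CC[C@H]1[C@@H]2OC(=O)[C@@](C)(O)[C@@H]2[C@]3(CCCN3)[C@@H]1CCCCO | intermediate
23 | N-chloro derivative of 22 | CC[C@H]1[C@@H]2OC(=O)[C@@](C)(O)[C@@H]2[C@]3(CCCN3Cl)[C@@H]1CCCCO | intermediate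
24 | 1-pyrroline of 22 (C=N between N and C-p) | CC[C@H]1[C@@H]2OC(=O)[C@@](C)(O)[C@@H]2[C@]3(CCC=N3)[C@@H]1CCCCO | intermediate
25 | 3-methylfuran-2(5H)-one | CC1=CCOC1=O | starting material
26 | triisopropyl[(3-methylfuran-2-yl)oxy]silane | Cc1ccoc1O[Si](C(C)C)(C(C)C)C(C)C | intermediate
27 | primary iodide of 24 (4-iodobutyl chain on C-e) | CC[C@H]1[C@@H]2OC(=O)[C@@](C)(O)[C@@H]2[C@]3(CCC=N3)[C@@H]1CCCCI | intermediate
28 | tetracyclic iminium iodide (rings A to D closed, C=N+ between N and C-p) | CC[C@H]1[C@@H]2OC(=O)[C@@](C)(O)[C@@H]2[C@@]23CCC=[N+]2CCCC[C@H]13.[I-] | intermediate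
29 | 2,3-didehydro-ring-E precursor of 30 (3-methyl-2(5H)-furanon-5-yl on C-p, threo) | CC[C@H]1[C@@H]2OC(=O)[C@@](C)(O)[C@@H]2[C@@]23CC[C@@H]([C@@H]4C=C(C)C(=O)O4)N2CCCC[C@H]13 | intermediate
30 | CNP0260919.2 (C-a R, C-b S, C-c S, C-d R, C-q S, C-e R, C-p S, ring E S,S) | CC[C@H]1[C@@H]2OC(=O)[C@@](C)(O)[C@@H]2[C@@]23CC[C@@H]([C@@H]4C[C@H](C)C(=O)O4)N2CCCC[C@H]13 | target

## Step count and least certain steps

Total step count: 17. Longest linear sequence: 14 steps (steps 3 to 14, 16 and 17 from 4 and 5; equally steps 1, 2, 5 to 14, 16 and 17 from 1).

Step 6 (key step). The most likely failure is insufficient discrimination between the two senses of conrotation, because the cyclising cation offers the phosphate only one hydrogen-bond contact. E1 loss of the β-hydrogen from the furfuryl cation may also compete. The fallback separates ionisation from stereocontrol. It sets out from 9, which is rearranged with the achiral Lewis acid Dy(OTf)3 in MeCN at 80 °C. This should give both trans products, 10 and its (5R,6S) diastereomer F1. Absolute configuration is then obtained by chromatographic resolution that rests on the stereocentre of the arm, not on the catalyst. The fallback returns to the route at 10.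

Step 16. The seven-membered closure by the imine nitrogen may be slow enough for intermolecular alkylation or enamine formation to intervene, and facial or threo discrimination in the Mannich addition may be low. The fallback forms the C-p–ring E bond before ring C and sets out from 22:
- Oxidation with Na2WO4 (cat.) and H2O2 should give the nitrone F8.
- Me3SiOTf-promoted addition of 26 should give the N-hydroxy pyrrolidine butenolide F9, with C-p epimers separated if both form.
- Zn in AcOH cleaves the N–O bond to the secondary amine F10.
- Appel iodination gives the iodide F11, which closes ring C by ordinary intramolecular amine alkylation (K2CO3, MeCN, heat).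

The fallback returns to the route at 29.

Step 7. The nucleophile may attack the N-face, or face selection may be poor, because the arm on C-d also shields the carbon face. The fallback lets hydrogen, not carbon, enter from the more accessible face, and sets out from 13 (either C-e epimer):
- Saegusa–Ito oxidation with Pd(OAc)2 in MeCN should give the β-substituted enone F2.
- Hydrogenation over Pd/C with pyridine (to spare the benzyl-type ether) should give the ketone F3 with the chain on the carbon face.
- Kinetic deprotonation with LiN(i-Pr)2 on the less hindered C-a side, then iodoethane, leads on.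

The fallback returns to the route at 15.

Step 8. Proton exchange between enolate and product may cause polyalkylation, or an enolate on the C-d side may form and expel the β-amino group. The fallback avoids a free enolate and sets out from 13:
- Mukaiyama aldol addition to acetaldehyde (TiCl4, CH2Cl2, −78 °C) should give the β-hydroxy ketone F4.
- Mesylation and elimination (MsCl, Et3N; DBU) should give the ethylidene ketone F5.
- Hydrogenation (Pd/C, pyridine) with brief base equilibration gives the trans ketone.

The fallback returns to the route at 15.

Step 9. Hydride may be delivered from the carbon face, since both faces of the ketone carry an α-substituent. The fallback corrects the centre by substitution and sets out from 15. Reduction then gives the C-b epimer F6. Mitsunobu reaction with 4-nitrobenzoic acid, PPh3 and diisopropyl azodicarboxylate should give the inverted ester F7, and methanolysis (K2CO3, MeOH) returns to the route at 16.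

Further compounds

F1 | step 6 | (5R,6S)-diastereomer of 10, arm unchanged | O=C1C=C[C@]2(CCCN2c2ccc(OC)cc2)[C@@H]1[C@H](C)CO[Si](c1ccccc1)(c1ccccc1)C(C)(C)C
F2 | step 7 | 9-{4-[(4-methoxybenzyl)oxy]butyl} analogue of 10 (chain on the enone β-carbon) | O=C1C=C(CCCCOCc3ccc(OC)cc3)[C@@]2(CCCN2c2ccc(OC)cc2)[C@H]1[C@H](C)CO[Si](c1ccccc1)(c1ccccc1)C(C)(C)C
F3 | step 7 | des-ethyl analogue of 15 (chain on the carbon face) | O=C1C[C@@H](CCCCOCc3ccc(OC)cc3)[C@@]2(CCCN2c2ccc(OC)cc2)[C@H]1[C@H](C)CO[Si](c1ccccc1)(c1ccccc1)C(C)(C)C
F4 | step 8 | 8-(1-hydroxyethyl) analogue of 15 (carbinol epimers) | CC(O)[C@H]1C(=O)[C@H]([C@H](C)CO[Si](c3ccccc3)(c3ccccc3)C(C)(C)C)[C@]2(CCCN2c2ccc(OC)cc2)[C@@H]1CCCCOCc1ccc(OC)cc1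
F5 | step 8 | (E)-8-ethylidene analogue of 15 | C/C=C1/C(=O)[C@H]([C@H](C)CO[Si](c3ccccc3)(c3ccccc3)C(C)(C)C)[C@]2(CCCN2c2ccc(OC)cc2)[C@@H]1CCCCOCc1ccc(OC)cc1
F6 | step 9 | C-b epimer of 16 (hydroxyl on the N-face) | CC[C@H]1[C@@H](O)[C@H]([C@H](C)CO[Si](c3ccccc3)(c3ccccc3)C(C)(C)C)[C@]2(CCCN2c2ccc(OC)cc2)[C@@H]1CCCCOCc1ccc(OC)cc1
F7 | step 9 | 4-nitrobenzoate of 16 | CC[C@H]1[C@H](OC(=O)c3ccc(cc3)[N+](=O)[O-])[C@H]([C@H](C)CO[Si](c3ccccc3)(c3ccccc3)C(C)(C)C)[C@]2(CCCN2c2ccc(OC)cc2)[C@@H]1CCCCOCc1ccc(OC)cc1
F8 | step 16 | nitrone of 22 (C=N+ to C-p, N–O−) | CC[C@H]1[C@@H]2OC(=O)[C@@](C)(O)[C@@H]2[C@]3(CCC=[N+]3[O-])[C@@H]1CCCCO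
F9 | step 16 | N-hydroxy pyrrolidine carrying the butenolide on C-p | CC[C@H]1[C@@H]2OC(=O)[C@@](C)(O)[C@@H]2[C@]3(CC[C@@H]([C@@H]4C=C(C)C(=O)O4)N3O)[C@@H]1CCCCO
F10 | step 16 | secondary amine from F9 | CC[C@H]1[C@@H]2OC(=O)[C@@](C)(O)[C@@H]2[C@]3(CC[C@@H]([C@@H]4C=C(C)C(=O)O4)N3)[C@@H]1CCCCO
F11 | step 16 | primary iodide of F10 | CC[C@H]1[C@@H]2OC(=O)[C@@](C)(O)[C@@H]2[C@]3(CC[C@@H]([C@@H]4C=C(C)C(=O)O4)N3)[C@@H]1CCCCI
A1 | alternative 1 | angular azido hydrindanone carrying rings D and E | CC[C@H]1[C@@H]2OC(=O)[C@@](C)(O)[C@@H]2[C@@]2(CC[C@H](N=[N+]=[N-])[C@@H]3C[C@H](C)C(=O)O3)C(=O)CCC[C@H]12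
A2 | alternative 1 | lactam of 30 (carbonyl at the azepane N–CH2 position) | CC[C@H]1[C@@H]2OC(=O)[C@@](C)(O)[C@@H]2[C@@]23CC[C@@H]([C@@H]4C[C@H](C)C(=O)O4)N2C(=O)CCC[C@H]13
A3 | alternative 2 | N-benzyl ten-membered lactam with ring alkene and glycidyl side chain | O=C1CC/C(C[C@@H]2CO2)=C\CCCCN1Cc1ccccc1
A4 | alternative 2 | tricyclic hydroxy lactam | C1[C@H](O)C[C@@]23CCC(=O)N2CCCC[C@H]13
A5 | alternative 3 | N-Boc 5-(2-silyloxyhex-5-enyl)-1,2-dihydropyrrol-3-one | CC(C)(C)OC(=O)N1CC(=O)C=C1C[C@@H](O[Si](C)(C)C(C)(C)C)CC=C
A6 | alternative 3 | cyclopenta-fused tetrahydroazepinone imine | O=C1CN=C2C[C@@H](O[Si](C)(C)C(C)(C)C)C[C@H]2CC1
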